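Ring C of the upper flavan unit (O1–C2–C3–C4–C4a–C8a) is disconnected as a formal [4+2] adduct of an O-aryl oxocarbenium ion (C4a=C8a–O1+=C2, from a phloroglucinol ether and a galloyl aldehyde) and the alkene C3=C4, an (E)-enol carbonate carried at C6 of protected epigallocatechin gallate. A chiral Brønsted acid triggers C2–C3 bond formation and Friedel–Crafts closure of C4–C4a in one operation (asymmetric oxa-Povarov reaction), creating C2, C3 and C4. The step exploits C2 as the benzylic carbon bound to O1 and C4 as the doubly benzylic carbon between the two electron-rich rings A. One hydrogenolysis then unveils the target.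

Key step: step 8

Assumption: one enantiomer of the acid in step 8 is taken to expose the face of the oxocarbenium ion that gives the (2R) upper unit; a model reaction settles the choice.

Step 1
Reactants: 1 (−)-epigallocatechin (EGC; 2R,3R)
Product: 2 5,7,3',4',5'-penta-O-benzyl-(−)-epigallocatechin
Conditions: BnBr (5.5 equiv), K2CO3, DMF, N2, 0 °C → rt
Reagents that add atoms: benzyl bromide, BrCc1ccccc1
Why: Williamson etherification with a carbonate base in dry DMF should benzylate only the five phenols, the far less acidic secondary C3 alcohol staying free for the next step and the C2 and C3 stereocentres staying untouched.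

Step 2
Reactants: 2 5,7,3',4',5'-penta-O-benzyl-(−)-epigallocatechin; 3 3,4,5-tris(benzyloxy)benzoic acid
Product: 4 octa-O-benzyl-EGCG
Conditions: DCC (1.5 equiv), DMAP (0.3 equiv), CH2Cl2, 0 °C → rt
Reagents that add atoms: none
Why: Steglich esterification (carbodiimide activation with acyl transfer by DMAP) should acylate the axial C3 hydroxyl with retention, since the C3–O bond is not broken.

Step 3
Reactants: 4 octa-O-benzyl-EGCG
Product: 5 8-bromo-octa-O-benzyl-EGCG
Conditions: NBS (1.0 equiv), CH2Cl2, −78 → −20 °C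
Reagents that add atoms: N-bromosuccinimide, O=C1CCC(=O)N1Br
Why: Electrophilic aromatic bromination should occur on the phloroglucinol-type ring A at C8, the less crowded of its two free positions (as is usual for perbenzylated flavan-3-ols), and the bromine then blocks this position until the last step.

Step 4
Reactants: 5 8-bromo-octa-O-benzyl-EGCG
Product: 6 8-bromo-6-iodo-octa-O-benzyl-EGCG
Conditions: NIS (1.1 equiv), TFA (cat.), CH2Cl2, 0 °C → rt
Reagents that add atoms: N-iodosuccinimide, O=C1CCC(=O)N1I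
Why: A second electrophilic aromatic substitution should go to C6, the only free and still the most activated carbon of ring A (two ortho oxygens and one para oxygen), giving a C–I bond that cross-coupling distinguishes from C–Br.

Step 5
Reactants: 6 8-bromo-6-iodo-octa-O-benzyl-EGCG; 7 (E)-2-(2-ethoxyvinyl)-4,4,5,5-tetramethyl-1,3,2-dioxaborolane
Product: 9 8-bromo-6-(2-oxoethyl)-octa-O-benzyl-EGCG (arylacetaldehyde), via (E)-enol ethyl ether 8 (not isolated)
Conditions: Pd(OAc)2 (5 mol %), SPhos (10 mol %), K3PO4 (2 equiv), toluene/H2O, 60 °C; then 1 M HCl, THF, rt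
Reagents that add atoms: water, O
Why: Suzuki–Miyaura coupling should be selective for the C–I bond over the hindered C–Br bond, and the enol ether is hydrolysed on acidic work-up (the boronate serves as an acetaldehyde enolate equivalent), which puts in place the two carbons that become C3 and C4.

Step 6
Reactants: 9 8-bromo-6-(2-oxoethyl)-octa-O-benzyl-EGCG
Product: 11 8-bromo-6-[(E)-2-(benzyloxycarbonyloxy)vinyl]-octa-O-benzyl-EGCG, via potassium (E)-enolate 10 (not isolated)
Conditions: KN(SiMe3)2 (1.05 equiv), THF, −78 °C (inverse addition); ClCO2Bn, −78 → 0 °C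
Reagents that add atoms: benzyl chloroformate, O=C(Cl)OCc1ccccc1
Why: Deprotonation of the benzylic α-carbon by the hindered amide base (inverse addition suppresses self-aldol reaction) gives the potassium enolate, in which the di-ortho-substituted aryl group should prefer to lie trans to the oxygen, and the hard chloroformate acylates it on oxygen with retention of geometry to give mainly the (E)-enol carbonate (any (Z)-isomer is removed by chromatography), a group that later leaves together with the benzyl ethers.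

Step 7
Reactants: 12 3,4,5-tris(benzyloxy)benzaldehyde; 13 3,5-bis(benzyloxy)phenol
Product: 15 [3,5-bis(benzyloxy)phenoxy][3,4,5-tris(benzyloxy)phenyl]methyl acetate (racemic mixed acetal), via α-chlorobenzyl acetate 14 (not isolated)
Conditions: 12, AcCl (3 equiv), ZnCl2 (1 mol %), CH2Cl2, −10 °C → rt, evaporate; then 13, Cs2CO3, MeCN, 0 °C; filtration through basic alumina
Reagents that add atoms: acetyl chloride, CC(Cl)=O
Why: Addition of the acyl chloride across the aldehyde C=O gives the α-chloroalkyl ester, whose highly ionisable benzylic chloride should be displaced by the phenoxide on oxygen (SN1-like O-alkylation, as in the preparation of acyloxyalkyl aryl ethers), giving an acetal that can ionise only to the O-aryl oxocarbenium ion.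

Step 8
Reactants: 11 8-bromo-6-[(E)-2-(benzyloxycarbonyloxy)vinyl]-octa-O-benzyl-EGCG; 15 [3,5-bis(benzyloxy)phenoxy][3,4,5-tris(benzyloxy)phenyl]methyl acetate
Product: 18 3-O-(benzyloxycarbonyl)-penta-O-benzyl-epigallocatechin-(4β→6)-8-bromo-octa-O-benzyl-epigallocatechin 3-O-gallate (upper unit 2R,3R, 2,3-cis-3,4-trans; lower unit 2R,3R), via O-aryl oxocarbenium ion 16 (not isolated), via benzylic cation 17 (not isolated)
Conditions: 3,3'-bis(2,4,6-triisopropylphenyl)-1,1'-binaphthyl-2,2'-diyl N-triflylphosphoramide (10 mol %, the enantiomer that delivers the (2R) upper unit), 11 (1.0 equiv), 15 (1.5 equiv, slow addition), toluene/CH2Cl2, 5 Å MS, −60 → −30 °C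
Reagents that add atoms: none
Why: Proposed new method: the chiral acid expels acetic acid from 15 to give the O-aryl oxocarbenium ion 16 as a chiral ion pair, C3 of alkene 11 adds to C2 (Prins-type), and the quinone-methide-like cation 17, stabilised by the lower ring A and by the carbonate carbonyl, is trapped at once by the ortho carbon of the upper ring A, which returns the proton to the catalyst; C2–C3 and C4–C4a thus form in one operation as a formal inverse-electron-demand [4+2] cycloaddition. The closest known reaction types are the oxa-Povarov reaction of O-aryl oxocarbenium ions with styrenes under achiral Lewis acids and the chiral-phosphoric-acid Povarov reaction of N-aryl iminium ions with β-substituted enecarbamates, whereas an enol carbonate partner and chiral-anion control have not been shown in the oxa series. Ring C closes by a 6-exo-trig Friedel–Crafts attack, the cationic C4=C(aryl) π bond lying outside the new ring and the attacking C4a=C8a bond inside it. C2 (R) is set by the chiral anion, which covers one face of the planar cation; C3 (R) follows from the relative topicity of the first bond formation, for which an open antiperiplanar transition state with the C3 hydrogen between O1 and the C2 aryl group and the carbonate oxygen gauche to O1 (the arrangement that makes (E)-crotyl nucleophiles syn-selective) gives the 2,3-cis array; C4 (4β, S in the target) is set in the closure through a half-chair with the C2 aryl group equatorial and the C4 aryl group pseudoaxial, away from the C5 benzyloxy group and anti to the C3 carbonate, whose dioxolanylium participation shields the same face, hence 3,4-trans. The step needs C3 and not C4 as the nucleophilic carbon, alkene and not arene attack on 16, and face control: the first rests on the 2,4,6-trioxygenated aryl group being a far stronger donor than the acylated enol oxygen, the second on slow addition of 15 to the alkene and on the C8 bromine that blocks the last free position of the lower ring A, the third on the catalyst.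

Step 9
Reactants: 18 protected dimer
Product: 19 CNP0204196.2, (−)-epigallocatechin-(4β→6)-(−)-epigallocatechin 3'-O-gallate (upper unit 2R,3R,4S; lower unit 2R,3R)
Conditions: H2 (1 atm), Pd(OH)2/C, NaOAc (1.5 equiv), THF/MeOH/H2O, rt; filtration under Ar
Reagents that add atoms: none
Why: Catalytic hydrogenolysis should cleave the thirteen benzyl ethers and the benzyl carbonate (which then loses CO2 to free the C3 hydroxyl) and reduce the aryl bromide in one operation, with acetate buffering the HBr so that the acid-labile C4–C6 bond, the gallate ester and all five stereocentres stay untouched.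

Compound list
1 | (−)-epigallocatechin (EGC; 2R,3R) | O[C@@H]1Cc2c(cc(O)cc2O)O[C@@H]1c1cc(O)c(O)c(O)c1 | starting material
2 | 5,7,3',4',5'-penta-O-benzyl-(−)-epigallocatechin (2R,3R) | O[C@@H]1Cc2c(cc(OCc3ccccc3)cc2OCc2ccccc2)O[C@@H]1c1cc(OCc2ccccc2)c(OCc2ccccc2)c(OCc2ccccc2)c1 | intermediate
3 | 3,4,5-tris(benzyloxy)benzoic acid | OC(=O)c1cc(OCc2ccccc2)c(OCc2ccccc2)c(OCc2ccccc2)c1 | starting material
4 | (2R,3R)-5,7-bis(benzyloxy)-2-[3,4,5-tris(benzyloxy)phenyl]chroman-3-yl 3,4,5-tris(benzyloxy)benzoate (octa-O-benzyl-EGCG) | O=C(O[C@@H]1Cc2c(cc(OCc3ccccc3)cc2OCc2ccccc2)O[C@@H]1c1cc(OCc2ccccc2)c(OCc2ccccc2)c(OCc2ccccc2)c1)c1cc(OCc2ccccc2)c(OCc2ccccc2)c(OCc2ccccc2)c1 | intermediate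
5 | 8-bromo-octa-O-benzyl-EGCG (2R,3R) | O=C(O[C@@H]1Cc2c(c(Br)c(OCc3ccccc3)cc2OCc2ccccc2)O[C@@H]1c1cc(OCc2ccccc2)c(OCc2ccccc2)c(OCc2ccccc2)c1)c1cc(OCc2ccccc2)c(OCc2ccccc2)c(OCc2ccccc2)c1 | intermediate
6 | 8-bromo-6-iodo-octa-O-benzyl-EGCG (2R,3R) | O=C(O[C@@H]1Cc2c(c(Br)c(OCc3ccccc3)c(I)c2OCc2ccccc2)O[C@@H]1c1cc(OCc2ccccc2)c(OCc2ccccc2)c(OCc2ccccc2)c1)c1cc(OCc2ccccc2)c(OCc2ccccc2)c(OCc2ccccc2)c1 | intermediate
7 | (E)-2-(2-ethoxyvinyl)-4,4,5,5-tetramethyl-1,3,2-dioxaborolane | CCO/C=C/B1OC(C)(C)C(C)(C)O1 | starting material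
8 | 8-bromo-6-[(E)-2-ethoxyvinyl]-octa-O-benzyl-EGCG (not isolated) | O=C(O[C@@H]1Cc2c(c(Br)c(OCc3ccccc3)c(/C=C/OCC)c2OCc2ccccc2)O[C@@H]1c1cc(OCc2ccccc2)c(OCc2ccccc2)c(OCc2ccccc2)c1)c1cc(OCc2ccccc2)c(OCc2ccccc2)c(OCc2ccccc2)c1 | intermediate
9 | 8-bromo-6-(2-oxoethyl)-octa-O-benzyl-EGCG (arylacetaldehyde) | O=C(O[C@@H]1Cc2c(c(Br)c(OCc3ccccc3)c(CC=O)c2OCc2ccccc2)O[C@@H]1c1cc(OCc2ccccc2)c(OCc2ccccc2)c(OCc2ccccc2)c1)c1cc(OCc2ccccc2)c(OCc2ccccc2)c(OCc2ccccc2)c1 | intermediate
10 | potassium (E)-enolate of 9 (not isolated) | O=C(O[C@@H]1Cc2c(c(Br)c(OCc3ccccc3)c(/C=C/[O-])c2OCc2ccccc2)O[C@@H]1c1cc(OCc2ccccc2)c(OCc2ccccc2)c(OCc2ccccc2)c1)c1cc(OCc2ccccc2)c(OCc2ccccc2)c(OCc2ccccc2)c1.[K+] | intermediate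
11 | 8-bromo-6-[(E)-2-(benzyloxycarbonyloxy)vinyl]-octa-O-benzyl-EGCG | O=C(O[C@@H]1Cc2c(c(Br)c(OCc3ccccc3)c(/C=C/OC(=O)OCc3ccccc3)c2OCc2ccccc2)O[C@@H]1c1cc(OCc2ccccc2)c(OCc2ccccc2)c(OCc2ccccc2)c1)c1cc(OCc2ccccc2)c(OCc2ccccc2)c(OCc2ccccc2)c1 | intermediate
12 | 3,4,5-tris(benzyloxy)benzaldehyde | O=Cc1cc(OCc2ccccc2)c(OCc2ccccc2)c(OCc2ccccc2)c1 | starting material
13 | 3,5-bis(benzyloxy)phenol | Oc1cc(OCc2ccccc2)cc(OCc2ccccc2)c1 | starting material
14 | chloro[3,4,5-tris(benzyloxy)phenyl]methyl acetate (racemic, not isolated) | CC(=O)OC(Cl)c1cc(OCc2ccccc2)c(OCc2ccccc2)c(OCc2ccccc2)c1 | intermediate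
15 | [3,5-bis(benzyloxy)phenoxy][3,4,5-tris(benzyloxy)phenyl]methyl acetate (racemic) | CC(=O)OC(Oc1cc(OCc2ccccc2)cc(OCc2ccccc2)c1)c1cc(OCc2ccccc2)c(OCc2ccccc2)c(OCc2ccccc2)c1 | intermediate
16 | O-[3,5-bis(benzyloxy)phenyl] oxocarbenium ion of 12 (cation of the chiral ion pair, not isolated) | C(=[O+]c1cc(OCc2ccccc2)cc(OCc2ccccc2)c1)c1cc(OCc2ccccc2)c(OCc2ccccc2)c(OCc2ccccc2)c1 | intermediate
17 | benzylic cation after C2–C3 bond formation (C2 and C3 set, C4 cationic, not isolated) | O=C(O[C@@H]1Cc2c(c(Br)c(OCc3ccccc3)c([CH+][C@@H](OC(=O)OCc3ccccc3)[C@H](Oc3cc(OCc4ccccc4)cc(OCc4ccccc4)c3)c3cc(OCc4ccccc4)c(OCc4ccccc4)c(OCc4ccccc4)c3)c2OCc2ccccc2)O[C@@H]1c1cc(OCc2ccccc2)c(OCc2ccccc2)c(OCc2ccccc2)c1)c1cc(OCc2ccccc2)c(OCc2ccccc2)c(OCc2ccccc2)c1 | intermediate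
18 | 3-O-(benzyloxycarbonyl)-penta-O-benzyl-epigallocatechin-(4β→6)-8-bromo-octa-O-benzyl-epigallocatechin 3-O-gallate (upper unit 2R,3R, 4-aryl trans to the C3 oxygen; lower unit 2R,3R) | O=C(O[C@@H]1Cc2c(c(Br)c(OCc3ccccc3)c([C@H]3c4c(OCc5ccccc5)cc(OCc5ccccc5)cc4O[C@H](c4cc(OCc5ccccc5)c(OCc5ccccc5)c(OCc5ccccc5)c4)[C@@H]3OC(=O)OCc3ccccc3)c2OCc2ccccc2)O[C@@H]1c1cc(OCc2ccccc2)c(OCc2ccccc2)c(OCc2ccccc2)c1)c1cc(OCc2ccccc2)c(OCc2ccccc2)c(OCc2ccccc2)c1 | intermediate
19 | CNP0204196.2, (−)-epigallocatechin-(4β→6)-(−)-epigallocatechin 3'-O-gallate (upper unit 2R,3R,4S; lower unit 2R,3R) | O=C(O[C@@H]1Cc2c(cc(O)c([C@H]3c4c(O)cc(O)cc4O[C@H](c4cc(O)c(O)c(O)c4)[C@@H]3O)c2O)O[C@@H]1c1cc(O)c(O)c(O)c1)c1cc(O)c(O)c(O)c1 | target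

Total step count: 9 steps. Longest linear sequence: 8 steps (steps 1, 2, 3, 4, 5, 6, 8 and 9, from (−)-epigallocatechin); step 7 is a one-step side branch.

Steps most likely to fail

Step 8 (the step under the label). The oxocarbenium ion may be intercepted by the electron-rich arene rings instead of the alkene, which leads to oligomers. The first bond formation may also take the other relative topicity, or the catalyst may give poor face control. The fallback leaves the cycloaddition and reaches the same compound by the known C4-cation coupling of flavan-3-ols. It sets out from 2 and 5. Oxidation of 2 at C4 with DDQ in the presence of 2-ethoxyethanol (CH2Cl2, rt) should give 4β-(2-ethoxyethoxy)-5,7,3',4',5'-penta-O-benzyl-(−)-epigallocatechin F1. Benzyl chloroformate with pyridine and DMAP should give its 3-O-benzyl carbonate F2. TMSOTf in CH2Cl2 at −78 °C should then ionise F2 at C4, and the cation is trapped by C6 of the C8-blocked nucleophile 5 (used in excess), the 3-O-acyl group directing 3,4-trans attack. The product is 18, where the route is rejoined.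

Step 7. The ambident phenoxide may be alkylated on carbon, the acetyl group may transfer from the chloro ester to the phenoxide, or the acetal may ionise during isolation. The fallback sets out from 13 and 3. Steglich esterification (DCC, DMAP, CH2Cl2) should give 3,5-bis(benzyloxy)phenyl 3,4,5-tris(benzyloxy)benzoate F3. Reduction with iBu2AlH at −78 °C and acetylation of the aluminium hemiacetal in the same flask (Ac2O, pyridine, DMAP), the reductive acetylation of esters, should give 15, where the route is rejoined.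

Step 4. Ring B may be iodinated in competition, or the crowded C6 may not react. The fallback sets out from 5. Vilsmeier–Haack formylation (POCl3, DMF), a weak electrophile that should attack only the most electron-rich ring, should give 8-bromo-6-formyl-octa-O-benzyl-EGCG F4. Wittig reaction with Ph3P=CHOMe (from (methoxymethyl)triphenylphosphonium chloride and KN(SiMe3)2) should give the methyl enol ether 8-bromo-6-(2-methoxyvinyl)-octa-O-benzyl-EGCG F5. Hydrolysis (1 M HCl, THF) should give 9, where the route is rejoined without 6 and 8.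

Further compounds
F1 | step 8 | 4β-(2-ethoxyethoxy)-5,7,3',4',5'-penta-O-benzyl-(−)-epigallocatechin (4-alkoxy trans to 3-OH) | CCOCCO[C@H]1c2c(OCc3ccccc3)cc(OCc3ccccc3)cc2O[C@H](c2cc(OCc3ccccc3)c(OCc3ccccc3)c(OCc3ccccc3)c2)[C@@H]1O
F2 | step 8 | 3-O-(benzyloxycarbonyl)-4β-(2-ethoxyethoxy)-5,7,3',4',5'-penta-O-benzyl-(−)-epigallocatechin | CCOCCO[C@H]1c2c(OCc3ccccc3)cc(OCc3ccccc3)cc2O[C@H](c2cc(OCc3ccccc3)c(OCc3ccccc3)c(OCc3ccccc3)c2)[C@@H]1OC(=O)OCc1ccccc1
F3 | step 7 | 3,5-bis(benzyloxy)phenyl 3,4,5-tris(benzyloxy)benzoate | O=C(Oc1cc(OCc2ccccc2)cc(OCc2ccccc2)c1)c1cc(OCc2ccccc2)c(OCc2ccccc2)c(OCc2ccccc2)c1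
F4 | step 4 | 8-bromo-6-formyl-octa-O-benzyl-EGCG (2R,3R) | O=C(O[C@@H]1Cc2c(c(Br)c(OCc3ccccc3)c(C=O)c2OCc2ccccc2)O[C@@H]1c1cc(OCc2ccccc2)c(OCc2ccccc2)c(OCc2ccccc2)c1)c1cc(OCc2ccccc2)c(OCc2ccccc2)c(OCc2ccccc2)c1
F5 | step 4 | 8-bromo-6-(2-methoxyvinyl)-octa-O-benzyl-EGCG (E/Z mixture) | O=C(O[C@@H]1Cc2c(c(Br)c(OCc3ccccc3)c(C=COC)c2OCc2ccccc2)O[C@@H]1c1cc(OCc2ccccc2)c(OCc2ccccc2)c(OCc2ccccc2)c1)c1cc(OCc2ccccc2)c(OCc2ccccc2)c(OCc2ccccc2)c1
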